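## The problem

The target is a biflavanoid. Two 2,3-trans-flavan-3-ol units with 7-hydroxylated (5-deoxy) rings A are joined by one C–C bond from C4 of the upper unit to C6′ of ring B of the lower unit, so lower ring B carries two neighbouring benzylic stereocentres, upper C4 and lower C2. Five stereocentres have to be set. Upper C2, C3 and C4 are contiguous and all-trans (2R,3S,4R), so C2 can control C3 and C4; lower C2 and C3 are trans (2R,3S) and can control each other; the two sets are insulated by the arene and each needs its own source of absolute configuration. Both C2–O1 bonds are para-alkoxybenzylic ethers, and lower C2 is also crowded by the ortho flavanyl group, so any step that ionises or displaces at these carbons risks epimerisation; the six phenols (two catechols) are oxidation-prone and must stay masked to the end. A biomimetic union of an upper C4 cation with a finished lower flavan is ruled out, because lower ring A (a resorcinol-type ether) is far more nucleophilic than C6′ of ring B; the C4–C6′ bond must exist before lower ring A is part of a flavan. The feature that allows this is the lower O1–C8a bond: it is an aryl–oxygen bond that touches no stereocentre, so lower ring C can be closed last from the C2 hydroxyl and a bromine at C8a of ring A while the C–O bonds at C2 and C3 stay intact. Closure with retention fixes the open-chain precursor as the anti (1R,2S) diol derivative; a syn diol, the product of dihydroxylating an (E)-1,3-diarylpropene, would close to the 2,3-cis ring.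

## Retrosynthesis

**27 ⇒ 26.** All eight O–benzyl bonds are cut. Benzyl ethers survive organomagnesium and organolithium reagents, borane, hydride and hot Cs2CO3, and one hydrogenolysis removes them; silyl or acyl groups on the two secondary hydroxyls would each add a cleavage step. The forward step must not cleave the two benzylic C2–O1 ring bonds.

**26 ⇒ 25.** The lower O1–C8a bond is cut. The neighbouring cuts are worse: O1–C2 would need a displacement at the hindered, ionisable lower C2, and C4–C4a a Friedel–Crafts closure next to competing electron-rich rings. Precursor 25 is acyclic in its lower half and lower ring A is reduced to a simple bromoarene. The forward reaction is an O-arylation of a hindered secondary alkoxide that must not lose a β-hydride.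

**25 ⇒ 24.** The C2–H bond of the carbinol is cut, giving ketone 24. The anti relation cannot come from alkene dihydroxylation (syn), and inversion at this benzylic carbon is unreliable. Chelation-controlled hydride delivery to the α-benzyloxy ketone gives the anti alcohol directly; the same C3 benzyl ether later blocks five-ring closure and leaves with the other benzyl groups. The forward step must be strongly anti-selective.

**24 ⇒ 12 + 22.** The bond from lower C2 to C1′ of ring B is cut. This is the convergent cut: aryl bromide 12 holds the complete upper unit and ring B, and Weinreb amide 22 holds lower C3, C4 and ring A. Only four steps follow the union. The forward step is acylation of a hindered aryllithium in the presence of a second aryl bromide.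

**22 ⇒ 21 ⇒ 19 + 16.** The lower C3–C4 bond is cut. Alkylation of the glycolate imide 19 with benzylic bromide 16 sets lower C3 under auxiliary control. Bromide 16 comes from 13 through 14 and 15; imide 19 comes from 17 and 18. Both partners are small and the reaction class is reliable.

**12 ⇒ 11 ⇒ 9 ⇒ 8 ⇒ 4 + 6.** In 11 the C3–O and C4–H bonds are cut: hydroboration of chromene 9 sets upper C3 and C4 from C2 in one step and gives the all-trans pattern. Chromene 9 comes from alcohol 8 by dehydration. In 8 the C4–C6′ bond is cut to flavanone 4 and the arylmagnesium reagent 7 from dibromide 6. A carbonyl addition is preferred to a Friedel–Crafts arylation because the site on ring B is fixed by the bromine pattern of 6, no cation is involved, and the second bromine becomes the handle for the union with 22.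

**4 ⇒ 2 + 3.** The bond from upper C2 to its aryl group is cut. Catalytic asymmetric conjugate addition of boronic acid 3 to chromone 2 sets upper C2 on a small, unhindered substrate. Chromone 2 comes from 1 and dibromide 6 from 5 by benzylation.

## Roads not taken

**Alternative 1:** The cut is the upper C4–C4a bond. The lower flavan would be finished first and carried on ring B into trans-epoxide A1, whose upper C2 oxygen already bears a 3-(benzyloxy)phenyl group. With Sc(OTf)3 in hexafluoroisopropanol the aryl ether ring would attack the benzylic epoxide carbon and close upper ring C, giving A2 with a free upper C3 hydroxyl.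
- Merits: a C–C bond, a ring and the C4 stereocentre arise together under catalytic, cold conditions; the epoxide fixes the 3,4-trans relation by inversion; no halide or hot base is needed. On these points it is at least the equal of the chosen plan, whose key step forms only a C–O bond at 110 °C.
- Weak points: the epoxide carbon is benzylic to lower ring B and para to a benzyloxy group, so opening will be cationic and inversion is not assured. The aryl ether at upper C2 is itself a para-alkoxybenzylic ether that the same acid can ionise. The intact lower ring A is a better π-nucleophile than the tethered ring and can intercept the cation. A1 also needs an acid-labile electron-rich epoxide and an etherification at a benzylic carbinol.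
- Comparison: the chosen plan uses no cation chemistry once the two halves are joined and makes lower ring A part of a flavan only in the last closure.

**Alternative 2:** The cut is the lower O1–C2 bond together with the C3–O bond; lower ring C is seen as the ring-expanded form of a 2-substituted 2,3-dihydrobenzofuran. With Zn(OAc)2 the mesylate A3 would ionise with participation of the ring oxygen to the bicyclic oxiranium ion A4, and acetate would open A4 at the former furan carbon to give acetate A5.
- Merits: two inversions make it stereospecific at both lower stereocentres; the precursor can come from a syn diol, so alkene dihydroxylation (which the chosen plan cannot use) becomes available; no transition metal or aryl bromide is needed.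
- Weak points: the ionising carbon is lower C2 itself, para-alkoxybenzylic and flanked by the upper unit, so an open cation is likely to precede participation and erode C2. Acetate should prefer the benzylic end of A4, which returns the five-membered ring. The ortho flavanyl group hinders backside approach of the ring oxygen. The acetate costs an extra cleavage.
- Comparison: the chosen plan never breaks a bond at lower C2 or C3 once they are set; this is what it sets against the shorter access to A3.

**Alternative 3:** The cut runs through upper ring C at C3–C4 and O1–C2. Benzhydrol A6, with the lower flavan complete and the carbinol carbon as upper C4, would be dehydrated by a chiral BINOL-derived phosphoric acid to ortho-quinone methide A7, which would add (E)-enol pivalate A8 in a [4+2] sense to give A9.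
- Merits: the most convergent road, with two bonds, one ring and three stereocentres in one catalytic operation; the E geometry translates into 2,3-trans. In step count for the upper unit it clearly beats the chosen plan (one step against six from 2).
- Weak points: A7 carries at its terminus an ortho-substituted aryl group bearing the whole lower unit, so its geometry and fit in the catalyst pocket are uncertain. An enol ester is a weak 2π donor compared with styrenes or enol ethers. Catalyst control must be matched with the stereocentres already in A6. Lower ring A of A6 can add to A7 in a Friedel–Crafts sense. The pivalate costs a separate cleavage.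
- Comparison: the chosen plan pays in steps but sets upper C2 with a catalyst on a small substrate, C3 and C4 by substrate-controlled hydroboration, and exposes no electrophile to lower ring A.

Key step: step 16

Assumption: in step 2 the (R) enantiomer of the pyridine–oxazoline ligand is taken to give (2S)-4, by the facial model of this catalyst with cyclic enones; the sense is checked on 4 and the ligand antipode is used if it proves opposite.

## Steps

Step 1
Reactants: 1 7-hydroxy-4H-chromen-4-one
Product: 2 7-(benzyloxy)-4H-chromen-4-one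
Conditions: BnBr, K2CO3, acetone, reflux
Reagents that add atoms: benzyl bromide, BrCc1ccccc1
Why: Williamson ether synthesis on the phenoxide; the chromone ring tolerates K2CO3 in acetone.

Step 2
Reactants: 2 7-(benzyloxy)-4H-chromen-4-one; 3 [3,4-bis(benzyloxy)phenyl]boronic acid
Product: 4 (2S)-7-(benzyloxy)-2-[3,4-bis(benzyloxy)phenyl]-2,3-dihydro-4H-chromen-4-one
Conditions: Pd(OCOCF3)2 (5 mol %), (R)-t-BuPyOx (6 mol %), NH4PF6, H2O, ClCH2CH2Cl, 60 °C
Reagents that add atoms: none
Why: Asymmetric conjugate addition of an arylboronic acid to a chromone catalysed by divalent palladium: transmetalation gives an arylpalladium species, the ligand-controlled insertion of C2=C3 sets upper C2, and water protonates the palladium enolate. The centre is S in the flavanone and becomes R by priority change once C3 is oxygenated.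

Step 3
Reactants: 5 4,5-dibromobenzene-1,2-diol
Product: 6 1,2-bis(benzyloxy)-4,5-dibromobenzene
Conditions: BnBr, K2CO3, DMF, 50 °C
Reagents that add atoms: benzyl bromide, BrCc1ccccc1
Why: Double Williamson ether synthesis; starting from the dibromocatechol fixes the bromine pattern without an aromatic bromination.

Step 4
Reactants: 6 1,2-bis(benzyloxy)-4,5-dibromobenzene; 4 (2S)-7-(benzyloxy)-2-[3,4-bis(benzyloxy)phenyl]-2,3-dihydro-4H-chromen-4-one
Product: 8 (2S)-7-(benzyloxy)-2-[3,4-bis(benzyloxy)phenyl]-4-[4,5-bis(benzyloxy)-2-bromophenyl]-3,4-dihydro-2H-chromen-4-ol as C4 epimers, via arylmagnesium chloride 7 (not isolated)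
Conditions: i-PrMgCl·LiCl, THF, −15 °C; then 4, LaCl3·2LiCl, THF, −20 → 0 °C; aq. NH4Cl
Reagents that add atoms: none
Why: Bromine–magnesium exchange is accelerated by the ortho bromine and stops after one exchange; kept cold, the ortho-bromoarylmagnesium does not lose MgBrCl to an aryne. LaCl3·2LiCl promotes 1,2-addition to the enolisable ketone over enolisation and retro-oxa-Michael opening, so C2 is preserved; the C4 configuration is irrelevant because it is removed in step 5.

Step 5
Reactants: 8 (2S)-7-(benzyloxy)-2-[3,4-bis(benzyloxy)phenyl]-4-[4,5-bis(benzyloxy)-2-bromophenyl]-3,4-dihydro-2H-chromen-4-ol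
Product: 9 (2S)-7-(benzyloxy)-2-[3,4-bis(benzyloxy)phenyl]-4-[4,5-bis(benzyloxy)-2-bromophenyl]-2H-chromene
Conditions: Burgess reagent, THF, 50 °C
Reagents that add atoms: none
Why: Burgess dehydration (syn elimination of the sulfamate ester) of a tertiary, doubly benzylic alcohol gives the C3=C4 alkene under neutral conditions, avoiding acid that could ionise the allylic, benzylic C2–O1 bond.

Step 6
Reactants: 9 (2S)-7-(benzyloxy)-2-[3,4-bis(benzyloxy)phenyl]-4-[4,5-bis(benzyloxy)-2-bromophenyl]-2H-chromene
Product: 11 (2R,3S,4S)-7-(benzyloxy)-2-[3,4-bis(benzyloxy)phenyl]-4-[4,5-bis(benzyloxy)-2-bromophenyl]-3,4-dihydro-2H-chromen-3-ol, via C3-alkylborane 10 (not isolated)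
Conditions: BH3·THF, THF, 0 °C → rt; then NaOH, H2O2, 0 °C → rt
Reagents that add atoms: hydrogen peroxide, OO
Why: Hydroboration–oxidation of a trisubstituted 1,1-diaryl alkene: boron adds to C3 on the face opposite the C2 aryl group, hydrogen is delivered syn to C4 so the C4 aryl group ends cis to the C2 aryl group, and oxidation with retention gives the 2,3-trans-3,4-trans alcohol. C3 and C4 are both set by C2; the C4 descriptor is S here only because the bromine raises the priority of ring B.

Step 7
Reactants: 11 (2R,3S,4S)-7-(benzyloxy)-2-[3,4-bis(benzyloxy)phenyl]-4-[4,5-bis(benzyloxy)-2-bromophenyl]-3,4-dihydro-2H-chromen-3-ol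
Product: 12 (2R,3S,4S)-3,7-bis(benzyloxy)-2-[3,4-bis(benzyloxy)phenyl]-4-[4,5-bis(benzyloxy)-2-bromophenyl]-3,4-dihydro-2H-chromene
Conditions: BnBr, NaH, n-Bu4NI (cat.), DMF, 0 °C → rt
Reagents that add atoms: benzyl bromide, BrCc1ccccc1
Why: Williamson O-benzylation of the equatorial secondary alkoxide; no stereocentre is acidic enough to be touched.

Step 8
Reactants: 13 2-bromo-4-hydroxybenzaldehyde
Product: 14 4-(benzyloxy)-2-bromobenzaldehyde
Conditions: BnBr, K2CO3, DMF, rt
Reagents that add atoms: benzyl bromide, BrCc1ccccc1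
Why: Williamson ether synthesis on the phenoxide.

Step 9
Reactants: 14 4-(benzyloxy)-2-bromobenzaldehyde
Product: 15 [4-(benzyloxy)-2-bromophenyl]methanol
Conditions: NaBH4, MeOH/THF, 0 °C
Reagents that add atoms: none
Why: Borohydride reduction of the aldehyde; the aryl bromide and benzyl ether are inert.

Step 10
Reactants: 15 [4-(benzyloxy)-2-bromophenyl]methanol
Product: 16 4-(benzyloxy)-2-bromo-1-(bromomethyl)benzene
Conditions: PBr3, CH2Cl2, 0 °C
Reagents that add atoms: phosphorus tribromide, BrP(Br)Br
Why: Conversion of a benzylic alcohol to the bromide through the phosphite ester; the para-alkoxybenzyl bromide is used without storage.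

Step 11
Reactants: 17 (4R)-4-benzyl-1,3-oxazolidin-2-one; 18 (benzyloxy)acetyl chloride
Product: 19 (4R)-4-benzyl-3-[(benzyloxy)acetyl]-1,3-oxazolidin-2-one
Conditions: Et3N, DMAP (cat.), CH2Cl2, 0 °C → rt
Reagents that add atoms: none
Why: DMAP-catalysed N-acylation of the oxazolidinone by the acid chloride.

Step 12
Reactants: 19 (4R)-4-benzyl-3-[(benzyloxy)acetyl]-1,3-oxazolidin-2-one; 16 4-(benzyloxy)-2-bromo-1-(bromomethyl)benzene
Product: 21 (4R)-4-benzyl-3-{(2S)-2-(benzyloxy)-3-[4-(benzyloxy)-2-bromophenyl]propanoyl}-1,3-oxazolidin-2-one, via sodium (Z)-enolate 20 (not isolated)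
Conditions: NaN(SiMe3)2, THF, −78 °C; then 16, −78 → −45 °C
Reagents that add atoms: none
Why: Evans-type asymmetric alkylation of a glycolate imide: the chelated (Z)-enolate is alkylated by the reactive benzylic bromide on the face opposite the C4 benzyl group of the auxiliary, which sets the (S) centre that becomes lower C3.

Step 13
Reactants: 21 (4R)-4-benzyl-3-{(2S)-2-(benzyloxy)-3-[4-(benzyloxy)-2-bromophenyl]propanoyl}-1,3-oxazolidin-2-one
Product: 22 (2S)-2-(benzyloxy)-3-[4-(benzyloxy)-2-bromophenyl]-N-methoxy-N-methylpropanamide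
Conditions: MeNHOMe·HCl, AlMe3, CH2Cl2, −10 °C → rt; aq. HCl
Reagents that add atoms: N,O-dimethylhydroxylamine hydrochloride, Cl.CNOC
Why: Weinreb transamination with an aluminium amide; the exocyclic carbonyl is activated by the α-oxygen and the non-basic conditions leave the α centre untouched.

Step 14
Reactants: 12 (2R,3S,4S)-3,7-bis(benzyloxy)-2-[3,4-bis(benzyloxy)phenyl]-4-[4,5-bis(benzyloxy)-2-bromophenyl]-3,4-dihydro-2H-chromene; 22 (2S)-2-(benzyloxy)-3-[4-(benzyloxy)-2-bromophenyl]-N-methoxy-N-methylpropanamide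
Product: 24 (2S)-2-(benzyloxy)-1-{4,5-bis(benzyloxy)-2-[(2R,3S,4R)-3,7-bis(benzyloxy)-2-[3,4-bis(benzyloxy)phenyl]-3,4-dihydro-2H-chromen-4-yl]phenyl}-3-[4-(benzyloxy)-2-bromophenyl]propan-1-one, via aryllithium 23 (not isolated)
Conditions: n-BuLi, THF, −78 °C; then 22, −78 → −40 °C; aq. NH4Cl
Reagents that add atoms: none
Why: Bromine–lithium exchange followed by Weinreb ketone synthesis; the chelated tetrahedral adduct prevents over-addition and masks the ketone until work-up, so the α centre is not enolised. This forms the bond from lower C2 to ring B.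

Step 15
Reactants: 24 (2S)-2-(benzyloxy)-1-{4,5-bis(benzyloxy)-2-[(2R,3S,4R)-3,7-bis(benzyloxy)-2-[3,4-bis(benzyloxy)phenyl]-3,4-dihydro-2H-chromen-4-yl]phenyl}-3-[4-(benzyloxy)-2-bromophenyl]propan-1-one
Product: 25 (1R,2S)-2-(benzyloxy)-1-{4,5-bis(benzyloxy)-2-[(2R,3S,4R)-3,7-bis(benzyloxy)-2-[3,4-bis(benzyloxy)phenyl]-3,4-dihydro-2H-chromen-4-yl]phenyl}-3-[4-(benzyloxy)-2-bromophenyl]propan-1-ol
Conditions: Zn(BH4)2, Et2O/CH2Cl2, −30 → 0 °C
Reagents that add atoms: none
Why: Chelation-controlled (Cram-chelate) reduction of an α-benzyloxy ketone: zinc bridges the carbonyl and ether oxygens and hydride enters from the side of the α-hydrogen, giving the anti (1R,2S) alcohol; lower C2 is set by lower C3.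

Step 16
Reactants: 25 (1R,2S)-2-(benzyloxy)-1-{4,5-bis(benzyloxy)-2-[(2R,3S,4R)-3,7-bis(benzyloxy)-2-[3,4-bis(benzyloxy)phenyl]-3,4-dihydro-2H-chromen-4-yl]phenyl}-3-[4-(benzyloxy)-2-bromophenyl]propan-1-ol
Product: 26 (2R,3S)-3,7-bis(benzyloxy)-2-{4,5-bis(benzyloxy)-2-[(2R,3S,4R)-3,7-bis(benzyloxy)-2-[3,4-bis(benzyloxy)phenyl]-3,4-dihydro-2H-chromen-4-yl]phenyl}-3,4-dihydro-2H-chromene
Conditions: CuI (20 mol %), 3,4,7,8-tetramethyl-1,10-phenanthroline (40 mol %), Cs2CO3, toluene, 110 °C, argon
Reagents that add atoms: none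
Why: Cs2CO3 deprotonates the C2 hydroxyl and the alkoxide binds phenanthroline-ligated monovalent copper; oxidative addition of the neighbouring C8a–Br bond is most simply written as giving a seven-membered oxa-cupracycle of trivalent copper, and reductive elimination forms O1–C8a and returns monovalent copper. The closest known reaction type is the intramolecular Ullmann-type copper-catalysed O-arylation of secondary alcohols with aryl bromides that gives chromans. Lower ring C closes in a 6-exo mode onto the sp2 carbon C8a, the C–Br bond lying outside the new ring. No stereocentre is formed: no bond to C2 or C3 is broken, so the anti (1R,2S) configuration of 25 becomes the 2,3-trans (2R,3S) ring. The step needs arylation of the C2 oxygen only; this is secured because it is the one free hydroxyl (the C3 oxygen is a benzyl ether, so no five-ring closure) and because 25 has a single aryl bromide, ortho to the tether. It also needs coupling of the alkoxide rather than loss of a β-hydride; copper alkoxides are much less prone to this than palladium alkoxides, and the benzyloxy group meta to bromine does not deactivate the C–Br bond.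

Step 17
Reactants: 26 (2R,3S)-3,7-bis(benzyloxy)-2-{4,5-bis(benzyloxy)-2-[(2R,3S,4R)-3,7-bis(benzyloxy)-2-[3,4-bis(benzyloxy)phenyl]-3,4-dihydro-2H-chromen-4-yl]phenyl}-3,4-dihydro-2H-chromene
Product: 27 (2R,3S)-2-{2-[(2R,3S,4R)-2-(3,4-dihydroxyphenyl)-3,7-dihydroxy-3,4-dihydro-2H-chromen-4-yl]-4,5-dihydroxyphenyl}-3,4-dihydro-2H-chromene-3,7-diol
Conditions: H2 (1 atm), Pd(OH)2/C, THF/MeOH, rt
Reagents that add atoms: none
Why: Hydrogenolysis of the eight benzyl ethers; O-benzyl groups are cleaved faster than the cyclic benzylic C2–O1 bonds of flavans, and the neutral medium protects the free catechols.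

## Compound list

1 | 7-hydroxy-4H-chromen-4-one | O=c1ccoc2cc(O)ccc12 | starting material
2 | 7-(benzyloxy)-4H-chromen-4-one | O=c1ccoc2cc(OCc3ccccc3)ccc12 | intermediate
3 | [3,4-bis(benzyloxy)phenyl]boronic acid | OB(O)c1ccc(OCc2ccccc2)c(OCc2ccccc2)c1 | starting material
4 | (2S)-7-(benzyloxy)-2-[3,4-bis(benzyloxy)phenyl]-2,3-dihydro-4H-chromen-4-one | O=C1C[C@@H](c2ccc(OCc3ccccc3)c(OCc3ccccc3)c2)Oc2cc(OCc3ccccc3)ccc12 | intermediate
5 | 4,5-dibromobenzene-1,2-diol | Oc1cc(Br)c(Br)cc1O | starting material
6 | 1,2-bis(benzyloxy)-4,5-dibromobenzene | Brc1cc(OCc2ccccc2)c(OCc2ccccc2)cc1Br | intermediate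
7 | [4,5-bis(benzyloxy)-2-bromophenyl]magnesium chloride | Cl[Mg]c1cc(OCc2ccccc2)c(OCc2ccccc2)cc1Br | intermediate (not isolated)
8 | (2S)-7-(benzyloxy)-2-[3,4-bis(benzyloxy)phenyl]-4-[4,5-bis(benzyloxy)-2-bromophenyl]-3,4-dihydro-2H-chromen-4-ol (C4 epimers, C4 left open) | OC1(c2cc(OCc3ccccc3)c(OCc3ccccc3)cc2Br)C[C@@H](c2ccc(OCc3ccccc3)c(OCc3ccccc3)c2)Oc2cc(OCc3ccccc3)ccc12 | intermediate
9 | (2S)-7-(benzyloxy)-2-[3,4-bis(benzyloxy)phenyl]-4-[4,5-bis(benzyloxy)-2-bromophenyl]-2H-chromene | Brc1cc(OCc2ccccc2)c(OCc2ccccc2)cc1C1=C[C@@H](c2ccc(OCc3ccccc3)c(OCc3ccccc3)c2)Oc2cc(OCc3ccccc3)ccc12 | intermediate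
10 | [(2S,3S,4S)-7-(benzyloxy)-2-[3,4-bis(benzyloxy)phenyl]-4-[4,5-bis(benzyloxy)-2-bromophenyl]-3,4-dihydro-2H-chromen-3-yl]borane (boron trans to both aryl groups) | Brc1cc(OCc2ccccc2)c(OCc2ccccc2)cc1[C@@H]1c3ccc(OCc4ccccc4)cc3O[C@H](c3ccc(OCc4ccccc4)c(OCc4ccccc4)c3)[C@H]1B | intermediate (not isolated)
11 | (2R,3S,4S)-7-(benzyloxy)-2-[3,4-bis(benzyloxy)phenyl]-4-[4,5-bis(benzyloxy)-2-bromophenyl]-3,4-dihydro-2H-chromen-3-ol (2,3-trans-3,4-trans) | Brc1cc(OCc2ccccc2)c(OCc2ccccc2)cc1[C@@H]1c3ccc(OCc4ccccc4)cc3O[C@H](c3ccc(OCc4ccccc4)c(OCc4ccccc4)c3)[C@H]1O | intermediate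
12 | (2R,3S,4S)-3,7-bis(benzyloxy)-2-[3,4-bis(benzyloxy)phenyl]-4-[4,5-bis(benzyloxy)-2-bromophenyl]-3,4-dihydro-2H-chromene | Brc1cc(OCc2ccccc2)c(OCc2ccccc2)cc1[C@@H]1c3ccc(OCc4ccccc4)cc3O[C@H](c3ccc(OCc4ccccc4)c(OCc4ccccc4)c3)[C@H]1OCc1ccccc1 | intermediate
13 | 2-bromo-4-hydroxybenzaldehyde | O=Cc1ccc(O)cc1Br | starting material
14 | 4-(benzyloxy)-2-bromobenzaldehyde | O=Cc1ccc(OCc2ccccc2)cc1Br | intermediate
15 | [4-(benzyloxy)-2-bromophenyl]methanol | OCc1ccc(OCc2ccccc2)cc1Br | intermediate
16 | 4-(benzyloxy)-2-bromo-1-(bromomethyl)benzene | BrCc1ccc(OCc2ccccc2)cc1Br | intermediate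
17 | (4R)-4-benzyl-1,3-oxazolidin-2-one | O=C1N[C@H](Cc2ccccc2)CO1 | starting material
18 | (benzyloxy)acetyl chloride | O=C(Cl)COCc1ccccc1 | starting material
19 | (4R)-4-benzyl-3-[(benzyloxy)acetyl]-1,3-oxazolidin-2-one | O=C(COCc1ccccc1)N1[C@H](Cc2ccccc2)COC1=O | intermediate
20 | sodium (Z)-enolate of 19 | [Na+].[O-]/C(=C\OCc1ccccc1)N1[C@H](Cc2ccccc2)COC1=O | intermediate (not isolated)
21 | (4R)-4-benzyl-3-{(2S)-2-(benzyloxy)-3-[4-(benzyloxy)-2-bromophenyl]propanoyl}-1,3-oxazolidin-2-one | Brc1cc(OCc2ccccc2)ccc1C[C@H](OCc1ccccc1)C(=O)N1[C@H](Cc2ccccc2)COC1=O | intermediate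
22 | (2S)-2-(benzyloxy)-3-[4-(benzyloxy)-2-bromophenyl]-N-methoxy-N-methylpropanamide | Brc1cc(OCc2ccccc2)ccc1C[C@H](OCc1ccccc1)C(=O)N(C)OC | intermediate
23 | {4,5-bis(benzyloxy)-2-[(2R,3S,4R)-3,7-bis(benzyloxy)-2-[3,4-bis(benzyloxy)phenyl]-3,4-dihydro-2H-chromen-4-yl]phenyl}lithium | [Li]c1cc(OCc2ccccc2)c(OCc2ccccc2)cc1[C@@H]1c3ccc(OCc4ccccc4)cc3O[C@H](c3ccc(OCc4ccccc4)c(OCc4ccccc4)c3)[C@H]1OCc1ccccc1 | intermediate (not isolated)
24 | (2S)-2-(benzyloxy)-1-{4,5-bis(benzyloxy)-2-[(2R,3S,4R)-3,7-bis(benzyloxy)-2-[3,4-bis(benzyloxy)phenyl]-3,4-dihydro-2H-chromen-4-yl]phenyl}-3-[4-(benzyloxy)-2-bromophenyl]propan-1-one | Brc1cc(OCc2ccccc2)ccc1C[C@H](OCc1ccccc1)C(=O)c1cc(OCc2ccccc2)c(OCc2ccccc2)cc1[C@@H]1c3ccc(OCc4ccccc4)cc3O[C@H](c3ccc(OCc4ccccc4)c(OCc4ccccc4)c3)[C@H]1OCc1ccccc1 | intermediate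
25 | (1R,2S)-2-(benzyloxy)-1-{4,5-bis(benzyloxy)-2-[(2R,3S,4R)-3,7-bis(benzyloxy)-2-[3,4-bis(benzyloxy)phenyl]-3,4-dihydro-2H-chromen-4-yl]phenyl}-3-[4-(benzyloxy)-2-bromophenyl]propan-1-ol (anti) | Brc1cc(OCc2ccccc2)ccc1C[C@H](OCc1ccccc1)[C@H](O)c1cc(OCc2ccccc2)c(OCc2ccccc2)cc1[C@@H]1c3ccc(OCc4ccccc4)cc3O[C@H](c3ccc(OCc4ccccc4)c(OCc4ccccc4)c3)[C@H]1OCc1ccccc1 | intermediate
26 | (2R,3S)-3,7-bis(benzyloxy)-2-{4,5-bis(benzyloxy)-2-[(2R,3S,4R)-3,7-bis(benzyloxy)-2-[3,4-bis(benzyloxy)phenyl]-3,4-dihydro-2H-chromen-4-yl]phenyl}-3,4-dihydro-2H-chromene | C(c1ccccc1)Oc1ccc2c(c1)O[C@H](c1cc(OCc3ccccc3)c(OCc3ccccc3)cc1[C@@H]1c3ccc(OCc4ccccc4)cc3O[C@H](c3ccc(OCc4ccccc4)c(OCc4ccccc4)c3)[C@H]1OCc1ccccc1)[C@@H](OCc1ccccc1)C2 | intermediate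
27 | (2R,3S)-2-{2-[(2R,3S,4R)-2-(3,4-dihydroxyphenyl)-3,7-dihydroxy-3,4-dihydro-2H-chromen-4-yl]-4,5-dihydroxyphenyl}-3,4-dihydro-2H-chromene-3,7-diol | Oc1ccc2c(c1)O[C@H](c1cc(O)c(O)cc1[C@@H]1c3ccc(O)cc3O[C@H](c3ccc(O)c(O)c3)[C@H]1O)[C@@H](O)C2 | target

## Step count and risks

Total step count: 17. Longest linear sequence: 10 steps (steps 1, 2, 4, 5, 6, 7, 14, 15, 16, 17).

**Step 16 (key step).** Most likely failure: slow C–O bond formation from the hindered secondary alkoxide, so that reduction of the C–Br bond or oxidation of the carbinol competes at 110 °C. Fallback: the bromide is exchanged for boron and the bond is made by oxidative copper coupling near room temperature. Setting out from 25, Miyaura borylation with B2pin2, Pd(dppf)Cl2 and KOAc in dioxane would give (1R,2S)-2-(benzyloxy)-1-{4,5-bis(benzyloxy)-2-[(2R,3S,4R)-3,7-bis(benzyloxy)-2-[3,4-bis(benzyloxy)phenyl]-3,4-dihydro-2H-chromen-4-yl]phenyl}-3-[4-(benzyloxy)-2-(4,4,5,5-tetramethyl-1,3,2-dioxaborolan-2-yl)phenyl]propan-1-ol F1 in place of the bromide. Intramolecular Chan–Lam etherification of F1 with Cu(OAc)2, pyridine, O2 and 4 Å sieves in CH2Cl2 would then return to the route at 26.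

**Step 2.** Most likely failure: eroded or reversed facial selectivity with the electron-rich boronic acid and chromone. Fallback: resolution by enantioselective reduction instead of enantioselective C–C formation. Setting out from 2 and 3, the same addition with the achiral ligand 2,2′-bipyridine would give racemic 7-(benzyloxy)-2-[3,4-bis(benzyloxy)phenyl]-2,3-dihydro-4H-chromen-4-one F2 as the substrate of a kinetic resolution. Asymmetric transfer hydrogenation of F2 with RuCl(p-cymene)[(R,R)-TsDPEN] and HCO2H/Et3N would reduce the (2R) enantiomer to (2R,4R)-7-(benzyloxy)-2-[3,4-bis(benzyloxy)phenyl]-3,4-dihydro-2H-chromen-4-ol F3 and leave the (2S) ketone. The unreacted ketone, separated from F3 by chromatography, rejoins the route at 4.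

**Step 6.** Most likely failure: slow or face-unselective hydroboration because the C4 aryl group shields the alkene.

**Step 14.** Most likely failure: bromine–lithium exchange between aryllithium 23 and the aryl bromide of 22, or α-deprotonation of 22, both favoured by the slow attack of a hindered aryllithium on an amide. Fallback: use the faster aldehyde electrophile and adjust the oxidation level afterwards. Setting out from 22, reduction with LiAlH4 at −78 °C would give (2S)-2-(benzyloxy)-3-[4-(benzyloxy)-2-bromophenyl]propanal F4 as the electrophile. Addition of aryllithium 23, made from 12 as in step 14, to F4 at −78 °C would give 2-(benzyloxy)-1-{4,5-bis(benzyloxy)-2-[(2R,3S,4R)-3,7-bis(benzyloxy)-2-[3,4-bis(benzyloxy)phenyl]-3,4-dihydro-2H-chromen-4-yl]phenyl}-3-[4-(benzyloxy)-2-bromophenyl]propan-1-ol F5 as a mixture of C1 epimers. Dess–Martin oxidation of F5 would rejoin the route at 24.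

**Step 15.** Most likely failure: poor facial selectivity if the twisted, hindered aryl ketone does not hold the zinc chelate. Fallback: reagent control in place of substrate control. Setting out from 24, reduction with BH3·SMe2 and the (R)-configured 2-methyl-CBS-oxazaborolidine, taking the aryl group as the larger substituent, would give 25 directly; no new compound arises.

## Further compounds

F1 | step 16 | (1R,2S)-2-(benzyloxy)-1-{4,5-bis(benzyloxy)-2-[(2R,3S,4R)-3,7-bis(benzyloxy)-2-[3,4-bis(benzyloxy)phenyl]-3,4-dihydro-2H-chromen-4-yl]phenyl}-3-[4-(benzyloxy)-2-(4,4,5,5-tetramethyl-1,3,2-dioxaborolan-2-yl)phenyl]propan-1-ol | CC1(C)OB(OC1(C)C)c1cc(OCc2ccccc2)ccc1C[C@H](OCc1ccccc1)[C@H](O)c1cc(OCc2ccccc2)c(OCc2ccccc2)cc1[C@@H]1c3ccc(OCc4ccccc4)cc3O[C@H](c3ccc(OCc4ccccc4)c(OCc4ccccc4)c3)[C@H]1OCc1ccccc1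
F2 | step 2 | racemic 7-(benzyloxy)-2-[3,4-bis(benzyloxy)phenyl]-2,3-dihydro-4H-chromen-4-one | O=C1CC(c2ccc(OCc3ccccc3)c(OCc3ccccc3)c2)Oc2cc(OCc3ccccc3)ccc12
F3 | step 2 | (2R,4R)-7-(benzyloxy)-2-[3,4-bis(benzyloxy)phenyl]-3,4-dihydro-2H-chromen-4-ol (2,4-cis) | O[C@@H]1C[C@H](c2ccc(OCc3ccccc3)c(OCc3ccccc3)c2)Oc2cc(OCc3ccccc3)ccc12
F4 | step 14 | (2S)-2-(benzyloxy)-3-[4-(benzyloxy)-2-bromophenyl]propanal | Brc1cc(OCc2ccccc2)ccc1C[C@H](OCc1ccccc1)C=O
F5 | step 14 | 2-(benzyloxy)-1-{4,5-bis(benzyloxy)-2-[(2R,3S,4R)-3,7-bis(benzyloxy)-2-[3,4-bis(benzyloxy)phenyl]-3,4-dihydro-2H-chromen-4-yl]phenyl}-3-[4-(benzyloxy)-2-bromophenyl]propan-1-ol, (2S), mixture of C1 epimers | Brc1cc(OCc2ccccc2)ccc1C[C@H](OCc1ccccc1)C(O)c1cc(OCc2ccccc2)c(OCc2ccccc2)cc1[C@@H]1c3ccc(OCc4ccccc4)cc3O[C@H](c3ccc(OCc4ccccc4)c(OCc4ccccc4)c3)[C@H]1OCc1ccccc1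
F0 | step 15 | none | none
A1 | alternative 1 | benzyl-protected lower flavan carrying on ring B the trans-epoxide whose upper C2 bears a 3-(benzyloxy)phenyl ether | C(c1ccccc1)Oc1ccc2c(c1)O[C@H](c1cc(OCc3ccccc3)c(OCc3ccccc3)cc1[C@H]5O[C@@H]5[C@H](Oc6cccc(OCc7ccccc7)c6)c6ccc(OCc7ccccc7)c(OCc7ccccc7)c6)[C@@H](OCc1ccccc1)C2
A2 | alternative 1 | hepta-O-benzyl target with free upper C3 hydroxyl | C(c1ccccc1)Oc1ccc2c(c1)O[C@H](c1cc(OCc3ccccc3)c(OCc3ccccc3)cc1[C@@H]1c3ccc(OCc4ccccc4)cc3O[C@H](c3ccc(OCc4ccccc4)c(OCc4ccccc4)c3)[C@H]1O)[C@@H](OCc1ccccc1)C2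
A3 | alternative 2 | mesylate of the 6-(benzyloxy)-2-(α-hydroxybenzyl)-2,3-dihydrobenzofuran carrying the protected upper unit | C(c1ccccc1)Oc1ccc2c(c1)O[C@H](C2)[C@@H](OS(C)(=O)=O)c1cc(OCc3ccccc3)c(OCc3ccccc3)cc1[C@@H]1c3ccc(OCc4ccccc4)cc3O[C@H](c3ccc(OCc4ccccc4)c(OCc4ccccc4)c3)[C@H]1OCc1ccccc1
A4 | alternative 2 | bicyclic oxiranium ion formed from A3 | C(c1ccccc1)Oc1ccc2c(c1)[O+]1[C@H](C2)[C@H]1c1cc(OCc3ccccc3)c(OCc3ccccc3)cc1[C@@H]1c3ccc(OCc4ccccc4)cc3O[C@H](c3ccc(OCc4ccccc4)c(OCc4ccccc4)c3)[C@H]1OCc1ccccc1
A5 | alternative 2 | protected target as the lower C3 acetate | C(c1ccccc1)Oc1ccc2c(c1)O[C@H](c1cc(OCc3ccccc3)c(OCc3ccccc3)cc1[C@@H]1c3ccc(OCc4ccccc4)cc3O[C@H](c3ccc(OCc4ccccc4)c(OCc4ccccc4)c3)[C@H]1OCc1ccccc1)[C@@H](OC(C)=O)C2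
A6 | alternative 3 | 2-hydroxybenzhydrol carrying the benzyl-protected lower flavan (carbinol configuration open) | C(c1ccccc1)Oc1ccc2c(c1)O[C@H](c1cc(OCc3ccccc3)c(OCc3ccccc3)cc1C(O)c1ccc(OCc3ccccc3)cc1O)[C@@H](OCc1ccccc1)C2
A7 | alternative 3 | ortho-quinone methide formed from A6 (alkene geometry open) | O=C1C=C(OCc2ccccc2)C=CC1=Cc1cc(OCc2ccccc2)c(OCc2ccccc2)cc1[C@H]1Oc2cc(OCc3ccccc3)ccc2C[C@@H]1OCc1ccccc1
A8 | alternative 3 | (E)-2-[3,4-bis(benzyloxy)phenyl]ethenyl pivalate | CC(C)(C)C(=O)O/C=C/c1ccc(OCc2ccccc2)c(OCc2ccccc2)c1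
A9 | alternative 3 | protected target as the upper C3 pivalate | C(c1ccccc1)Oc1ccc2c(c1)O[C@H](c1cc(OCc3ccccc3)c(OCc3ccccc3)cc1[C@@H]1c3ccc(OCc4ccccc4)cc3O[C@H](c3ccc(OCc4ccccc4)c(OCc4ccccc4)c3)[C@H]1OC(=O)C(C)(C)C)[C@@H](OCc1ccccc1)C2
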